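The pyranone ring is disconnected at both of its bonds to the benzo ring, O1–C8a and C4–C4a. Because the C5 and C8 hydroxyls sit para to each other, C4a and C8a are the two equivalent carbons of a symmetrical 3,6-dimethoxybenzyne, so no regiochemistry arises. In the key step the alkoxide of an (R)-3-silyloxy ester (the O1–C2–C3–C4 unit, with C2 already set by Noyori hydrogenation) adds to this aryne and the resulting aryl anion closes onto the ester, making the aryl ether and the aryl ketone in one operation. The precursors are the trimethylsilyl ether of methyl (R)-3-hydroxyoctadecanoate and an ortho-silylaryl triflate; double O-demethylation finishes the route.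

Key step: step 6

Remark: chromanone numbering (O-1, C-2, C-3, C-4, C-4a, C-5 to C-8, C-8a) is used throughout; 1 and 4 are taken as catalogue compounds.

Step 1
Reactants: 1 methyl 3-oxooctadecanoate
Product: 2 methyl (R)-3-hydroxyoctadecanoate
Conditions: H2 (50 atm), RuCl2[(R)-BINAP] (0.2 mol%), MeOH, 50 °C
Reagents that add atoms: none
Why: Noyori asymmetric hydrogenation of a β-keto ester: the substrate binds ruthenium through both carbonyl oxygens and the (R)-BINAP ligand should deliver hydride to the ketone face that gives the (R)-carbinol, the sense known for unbranched 3-oxoalkanoates.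

Step 2
Reactants: 2 methyl (R)-3-hydroxyoctadecanoate
Product: 3 methyl (R)-3-(trimethylsilyloxy)octadecanoate
Conditions: (Me3Si)2NH (0.7 equiv), Me3SiOTf (1 mol%), CH2Cl2, rt; evaporation, no aqueous work-up
Reagents that add atoms: hexamethyldisilazane, C[Si](C)(C)N[Si](C)(C)C
Why: Acid-catalysed O-silylation of a secondary alcohol with hexamethyldisilazane should be clean, releases only ammonia, and touches neither the stereocenter nor the ester.

Step 3
Reactants: 4 2,5-dimethoxyphenol
Product: 5 2,5-dimethoxyphenyl N-isopropylcarbamate
Conditions: i-PrNCO (1.5 equiv), Et3N (0.2 equiv), CH2Cl2, rt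
Reagents that add atoms: isopropyl isocyanate, CC(C)N=C=O
Why: Amine-catalysed addition of the phenol O–H to the isocyanate (carbamoylation) should install an N-monosubstituted carbamate that directs metalation and can later be removed under mild base.

Step 4
Reactants: 5 2,5-dimethoxyphenyl N-isopropylcarbamate
Product: 9 3,6-dimethoxy-2-(trimethylsilyl)phenyl N-isopropylcarbamate, via N-silyl carbamate 6 (not isolated), via ortho-lithiated carbamate 7 (not isolated), via bis-silylated carbamate 8 (not isolated)
Conditions: t-BuMe2SiOTf (1.1 equiv), TMEDA (1.1 equiv), Et2O, 0 °C to rt; then TMEDA (2 equiv), n-BuLi (2.2 equiv), −78 °C; then Me3SiCl (3 equiv), −78 °C to rt; aq. NaHSO4 work-up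
Reagents that add atoms: chlorotrimethylsilane, C[Si](C)(C)Cl
Why: Directed ortho metalation with in situ N-silylation: the silylated carbamate cannot fragment to an isocyanate, n-BuLi/TMEDA should remove the only hydrogen ortho to the carbamate (also ortho to a methoxy group, so both groups cooperate), Me3SiCl traps the aryllithium at −78 °C before an anionic Fries shift, and the N–Si bond is hydrolysed on acidic work-up.

Step 5
Reactants: 9 3,6-dimethoxy-2-(trimethylsilyl)phenyl N-isopropylcarbamate
Product: 11 3,6-dimethoxy-2-(trimethylsilyl)phenyl trifluoromethanesulfonate, via silylphenoxide 10 (not isolated)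
Conditions: DBU (1.5 equiv), Et2NH (1.3 equiv), MeCN, 40 °C; then PhNTf2 (1.5 equiv), rt
Reagents that add atoms: N-phenylbis(trifluoromethanesulfonimide), O=S(=O)(N(c1ccccc1)S(=O)(=O)C(F)(F)F)C(F)(F)F
Why: E1cB cleavage of the N–H carbamate (DBU removes N–H, the phenoxide leaves, Et2NH traps the isopropyl isocyanate as a urea) followed by O-triflation of the phenoxide with PhNTf2 in the same flask should give the ortho-silylaryl triflate without protodesilylation.

Step 6
Reactants: 3 methyl (R)-3-(trimethylsilyloxy)octadecanoate; 11 3,6-dimethoxy-2-(trimethylsilyl)phenyl trifluoromethanesulfonate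
Product: 15 (R)-5,8-dimethoxy-2-pentadecylchroman-4-one, via cesium alkoxide 12 (not isolated), via 3,6-dimethoxybenzyne 13 (not isolated), via aryl anion adduct 14 (not isolated)
Conditions: CsF (1.5 equiv), 18-crown-6 (1.5 equiv), THF, 0 °C to rt, 3 and 11 (1.3 equiv) added together by syringe pump; aq. NH4Cl
Reagents that add atoms: none
Why: Proposed new method: fluoride (and later the released methoxide) strips the silyl groups from both partners, so cesium alkoxide 12 and the symmetrical aryne 13 meet in an aprotic medium; O-addition of 12 to 13 gives the 2,6-dialkoxyaryl anion 14, which attacks the methyl ester and expels methoxide. The closest known reaction types are the fluoride-mediated annulation of arynes with methyl salicylates to xanthones, the insertion of arynes into the N–C(=O) bond of β-lactams, and the Parham cyclization of ortho-metalated aryl ethers onto tethered esters; an aliphatic β-alkoxide ester has not been shown in this role. The pyranone ring closes in the 6-exo-trig mode (aryl carbanion onto the ester C=O) directly after the intermolecular aryl C–O bond formation. No stereocenter is made: C-2 comes from 3 with its C–O and C–C bonds untouched, so the (R) configuration set in step 1 should be retained. The step needs C-acylation of 14 to beat protonation and needs no regiocontrol; the first is secured by the silyl ether (no O–H in the flask) and the low basicity of an aryl anion flanked by two alkoxy groups, the second by the twofold symmetry of 13. The methoxide is taken up by silicon as MeOSiMe3, which should keep strong base away from the enolisable product and so suppress retro-oxa-Michael ring opening.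

Step 7
Reactants: 15 (R)-5,8-dimethoxy-2-pentadecylchroman-4-one
Product: 16 (R)-5,8-dihydroxy-2-pentadecylchroman-4-one (target)
Conditions: BBr3 (5 equiv), CH2Cl2, −78 °C to 0 °C; MeOH, then H2O, under argon
Reagents that add atoms: none
Why: Lewis-acid O-demethylation of aryl methyl ethers with BBr3: both methoxy groups have a neighbouring oxygen (the C-4 carbonyl for C-5, O-1 for C-8) to anchor boron, bromide should attack the methyl carbons in preference to the secondary C-2, and low temperature should keep the pyranone ring and its stereocenter intact.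

Compound list
1 | methyl 3-oxooctadecanoate | CCCCCCCCCCCCCCCC(=O)CC(=O)OC | starting material
2 | methyl (R)-3-hydroxyoctadecanoate | CCCCCCCCCCCCCCC[C@@H](O)CC(=O)OC | intermediate
3 | methyl (R)-3-(trimethylsilyloxy)octadecanoate | CCCCCCCCCCCCCCC[C@@H](O[Si](C)(C)C)CC(=O)OC | intermediate
4 | 2,5-dimethoxyphenol | COc1ccc(OC)c(O)c1 | starting material
5 | 2,5-dimethoxyphenyl N-isopropylcarbamate | COc1ccc(OC)c(OC(=O)NC(C)C)c1 | intermediate
6 | 2,5-dimethoxyphenyl N-(tert-butyldimethylsilyl)-N-isopropylcarbamate | COc1ccc(OC)c(OC(=O)N(C(C)C)[Si](C)(C)C(C)(C)C)c1 | intermediate (not isolated)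
7 | 2-lithio-3,6-dimethoxyphenyl N-(tert-butyldimethylsilyl)-N-isopropylcarbamate | COc1ccc(OC)c(OC(=O)N(C(C)C)[Si](C)(C)C(C)(C)C)c1[Li] | intermediate (not isolated)
8 | 3,6-dimethoxy-2-(trimethylsilyl)phenyl N-(tert-butyldimethylsilyl)-N-isopropylcarbamate | COc1ccc(OC)c(OC(=O)N(C(C)C)[Si](C)(C)C(C)(C)C)c1[Si](C)(C)C | intermediate (not isolated)
9 | 3,6-dimethoxy-2-(trimethylsilyl)phenyl N-isopropylcarbamate | COc1ccc(OC)c(OC(=O)NC(C)C)c1[Si](C)(C)C | intermediate
10 | 3,6-dimethoxy-2-(trimethylsilyl)phenoxide, DBU-H+ salt | COc1ccc(OC)c([O-])c1[Si](C)(C)C.C1CCC2=[NH+]CCCN2CC1 | intermediate (not isolated)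
11 | 3,6-dimethoxy-2-(trimethylsilyl)phenyl trifluoromethanesulfonate | COc1ccc(OC)c(OS(=O)(=O)C(F)(F)F)c1[Si](C)(C)C | intermediate
12 | cesium (R)-1-methoxy-1-oxooctadecan-3-olate | CCCCCCCCCCCCCCC[C@@H]([O-])CC(=O)OC.[Cs+] | intermediate (not isolated)
13 | 3,6-dimethoxybenzyne (1,2-didehydro-3,6-dimethoxybenzene) | COC1=CC=C(OC)C#C1 | intermediate (not isolated)
14 | cesium 2-{[(R)-1-methoxy-1-oxooctadecan-3-yl]oxy}-3,6-dimethoxyphenide | CCCCCCCCCCCCCCC[C@@H](OC1=C(OC)C=CC(OC)=[C-]1)CC(=O)OC.[Cs+] | intermediate (not isolated)
15 | (R)-5,8-dimethoxy-2-pentadecylchroman-4-one | CCCCCCCCCCCCCCC[C@@H]1CC(=O)c2c(OC)ccc(OC)c2O1 | intermediate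
16 | (R)-5,8-dihydroxy-2-pentadecylchroman-4-one | CCCCCCCCCCCCCCC[C@@H]1CC(=O)c2c(O)ccc(O)c2O1 | target

Total step count: 7
Longest linear sequence: 5 steps (steps 3, 4, 5, 6, 7, from 2,5-dimethoxyphenol); the ester branch (steps 1, 2) joins at step 6.

Steps most likely to fail

1. Step 6 (proposed new method). Protonation or intramolecular α-deprotonation of the aryl anion may outrun acyl capture, giving an open-chain aryl ether or β-elimination. The alkoxide may also fragment by retro-aldol reaction or oligomerise by transesterification before it meets the aryne. The fallback makes the two bonds one after the other by known chemistry; it sets out from 1 and 4 and comes back at 15. Compound 1 would be hydrogenated as in step 1 but with RuCl2[(S)-BINAP] to methyl (S)-3-hydroxyoctadecanoate F1. Mitsunobu etherification of F1 with phenol 4 (PPh3, DIAD, toluene, 0 °C to rt) should give, with inversion, methyl (R)-3-(2,5-dimethoxyphenoxy)octadecanoate F2. Saponification (LiOH, THF/H2O, 0 °C) should give (R)-3-(2,5-dimethoxyphenoxy)octadecanoic acid F3. Intramolecular Friedel–Crafts acylation (trifluoroacetic anhydride, CH2Cl2, 0 °C) at the only free position ortho to the ether oxygen would then close the ring to 15.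

2. Step 7. Lewis-acid-induced opening of the pyranone ring by retro-oxa-Michael reaction and re-closure would erode the configuration at C-2. Cleavage at C-8 may also stall, and the hydroquinone may oxidise in air. The fallback sets out from 15 and comes back at 16. Oxidative demethylation with (NH4)2Ce(NO3)6 (2.5 equiv, MeCN/H2O, 0 °C) should give (R)-2-pentadecyl-2,3-dihydrochromene-4,5,8-trione F4. Immediate reduction of this quinone with aqueous Na2S2O4 (EtOAc/H2O, rt) would give 16 under neutral conditions.

3. Step 4. Lithiation may be accompanied by anionic Fries migration of the carbamoyl group or by attack of n-BuLi at the carbamate carbonyl or at silicon. The fallback uses an acetal directing group that cannot migrate; it sets out from 4 and comes back at 11, bypassing steps 3 to 5. Phenol 4 would be protected (MeOCH2Cl, i-Pr2NEt, CH2Cl2) as 1,4-dimethoxy-2-(methoxymethoxy)benzene F5. Lithiation between the two oxygen substituents (n-BuLi, TMEDA, THF, 0 °C) and quench with Me3SiCl should give [3,6-dimethoxy-2-(methoxymethoxy)phenyl]trimethylsilane F6. Mild acetal methanolysis (cat. HCl, MeOH, rt) should free 3,6-dimethoxy-2-(trimethylsilyl)phenol F7, and triflation (Tf2O, pyridine, CH2Cl2, 0 °C) would give 11.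

Further compounds
F1 | step 6 | methyl (S)-3-hydroxyoctadecanoate | CCCCCCCCCCCCCCC[C@H](O)CC(=O)OC
F2 | step 6 | methyl (R)-3-(2,5-dimethoxyphenoxy)octadecanoate | CCCCCCCCCCCCCCC[C@@H](Oc1cc(OC)ccc1OC)CC(=O)OC
F3 | step 6 | (R)-3-(2,5-dimethoxyphenoxy)octadecanoic acid | CCCCCCCCCCCCCCC[C@@H](Oc1cc(OC)ccc1OC)CC(=O)O
F4 | step 7 | (R)-2-pentadecyl-2,3-dihydrochromene-4,5,8-trione | CCCCCCCCCCCCCCC[C@@H]1CC(=O)C2=C(O1)C(=O)C=CC2=O
F5 | step 4 | 1,4-dimethoxy-2-(methoxymethoxy)benzene | COCOc1cc(OC)ccc1OC
F6 | step 4 | [3,6-dimethoxy-2-(methoxymethoxy)phenyl]trimethylsilane | COCOc1c(OC)ccc(OC)c1[Si](C)(C)C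
F7 | step 4 | 3,6-dimethoxy-2-(trimethylsilyl)phenol | COc1ccc(OC)c(O)c1[Si](C)(C)C
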